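**Retrosynthetic overview**

1. Locants: the naphthofuran (cacalol-type) unit is numbered O1, C2, C3, C3a, C4, C4a, C5–C8, C8a, C9 (bearing O9), C9a; the seco unit is a benzofuran with primed locants O1′ to C7a′. The target is (5S,8R,2′R,3′R).
2. The central dihydropyran ring holds the aryl ether oxygen O9 and, ortho to it on the same benzene ring, the benzylic carbon C8. This is an ortho-quinone methide retron. Its other two carbons, C2′(H)(O1′) and C3′(CH3)(aryl), are the former C2′=C3′ bond of a 3-methylbenzofuran. O9–C3′ and C8–C2′ are therefore disconnected together as an inverse-demand oxa-[4+2].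
3. The target has C2′ syn to the C5 methyl, so the methyl is carried as CH2–O–Si(iPr)2–O–C7′. This temporary silicon tether delivers the benzofuran to the required face and is then removed (CH2OH, CH2I, CH3).
4. Fragments: hydroxymethyl tetralone-furan 13 from 3,4-dimethoxytoluene (C5 by catalytic asymmetric hydroboration) and benzofuranol 21 from creosol (ortho-formylation, methylenation, hydroboration/Suzuki–Miyaura coupling).
5. Ring order: cacalol-unit carbocycle (Friedel–Crafts acylation), then its furan; seco-unit furan; last the dihydropyran, with dearomatisation to the cis-fused dihydrobenzofuran, in the key step.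

Key step: step 19

Remark (assumption on the chemistry): an untethered ortho-quinone methide with only a pseudoaxial C5 methyl is assumed to be attacked mainly anti to that group, which is the wrong sense for this target; the tether exists for that reason.

**Route**

Step 1
Reactants: 1 3,4-dimethoxytoluene
Product: 2 methyl 4-(4,5-dimethoxy-2-methylphenyl)-4-oxobutanoate
Conditions: methyl 4-chloro-4-oxobutanoate, AlCl3, CH2Cl2, 0 °C to rt
Reagents that add atoms: methyl 4-chloro-4-oxobutanoate, COC(=O)CCC(Cl)=O
Why: Friedel–Crafts acylation should occur at the ring position para to one methoxy group and ortho to the methyl group, the most activated accessible site.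

Step 2
Reactants: 2 methyl 4-(4,5-dimethoxy-2-methylphenyl)-4-oxobutanoate
Product: 3 methyl 4-(4,5-dimethoxy-2-methylphenyl)pent-4-enoate
Conditions: Ph3PCH3Br, KOtBu, THF, 0 °C to rt
Reagents that add atoms: methyltriphenylphosphonium bromide, C[P+](c1ccccc1)(c1ccccc1)c1ccccc1.[Br-]
Why: Wittig methylenation; the non-stabilised ylide should attack the aryl ketone in preference to the ester.

Step 3
Reactants: 3 methyl 4-(4,5-dimethoxy-2-methylphenyl)pent-4-enoate
Product: 5 methyl (4S)-4-(4,5-dimethoxy-2-methylphenyl)-5-hydroxypentanoate, via pinacol boronate 4 (not isolated)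
Conditions: (L*)CoCl2 (L* = chiral iminopyridine–oxazoline ligand, 2 mol%), NaBHEt3 (6 mol%), HBpin, THF, rt; then H2O2, pH 7 phosphate buffer, 0 °C
Reagents that add atoms: hydrogen peroxide, OO (oxygen of CH2OH); pinacolborane, B1OC(C)(C)C(C)(C)O1 (boron stays only in intermediate 4)
Why: Cobalt-hydride-catalysed enantioselective anti-Markovnikov hydroboration of a 1,1-disubstituted aryl alkene, then stereoretentive C–B oxidation; the ligand enantiomer chosen for S sets the benzylic stereocentre when hydride adds to the internal carbon.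

Step 4
Reactants: 5 methyl (4S)-4-(4,5-dimethoxy-2-methylphenyl)-5-hydroxypentanoate
Product: 6 methyl (4S)-4-(4,5-dimethoxy-2-methylphenyl)-5-(pivaloyloxy)pentanoate
Conditions: PivCl, pyridine, DMAP (cat.), CH2Cl2, 0 °C
Reagents that add atoms: pivaloyl chloride, CC(C)(C)C(Cl)=O
Why: Acylation of the primary alcohol; the pivalate is chosen because it should survive the Lewis and Brønsted acids of steps 6 to 9.

Step 5
Reactants: 6 methyl (4S)-4-(4,5-dimethoxy-2-methylphenyl)-5-(pivaloyloxy)pentanoate
Product: 7 (4S)-4-(4,5-dimethoxy-2-methylphenyl)-5-(pivaloyloxy)pentanoic acid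
Conditions: LiOH, THF/H2O, 0 °C; HCl work-up
Reagents that add atoms: lithium hydroxide, [Li+].[OH-] (oxygen of the acid)
Why: Saponification; the unhindered methyl ester should hydrolyse much faster than the pivalate at 0 °C.

Step 6
Reactants: 7 (4S)-4-(4,5-dimethoxy-2-methylphenyl)-5-(pivaloyloxy)pentanoic acid
Product: 9 [(1S)-5,6-dimethoxy-8-methyl-4-oxo-1,2,3,4-tetrahydronaphthalen-1-yl]methyl pivalate, via acid chloride 8 (not isolated)
Conditions: (COCl)2, DMF (cat.), CH2Cl2, 0 °C; then SnCl4, CH2Cl2, −20 °C to 0 °C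
Reagents that add atoms: oxalyl chloride, O=C(Cl)C(Cl)=O (chlorine stays only in intermediate 8)
Why: Intramolecular Friedel–Crafts acylation; with the other ortho position blocked by methyl, six-ring closure can only occur ortho to the methoxy group, and the stereocentre is not touched.

Step 7
Reactants: 9 [(1S)-5,6-dimethoxy-8-methyl-4-oxo-1,2,3,4-tetrahydronaphthalen-1-yl]methyl pivalate
Product: 10 [(1S)-5,6-dihydroxy-8-methyl-4-oxo-1,2,3,4-tetrahydronaphthalen-1-yl]methyl pivalate
Conditions: BBr3, CH2Cl2, −78 °C to 0 °C; H2O work-up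
Reagents that add atoms: none
Why: Lewis-acid cleavage of both aryl methyl ethers (BBr3 demethylation); ketone and pivalate should survive at low temperature.

Step 8
Reactants: 10 [(1S)-5,6-dihydroxy-8-methyl-4-oxo-1,2,3,4-tetrahydronaphthalen-1-yl]methyl pivalate
Product: 11 [(1S)-5-hydroxy-8-methyl-4-oxo-6-(2-oxopropoxy)-1,2,3,4-tetrahydronaphthalen-1-yl]methyl pivalate
Conditions: chloroacetone, K2CO3, KI (cat.), acetone, rt
Reagents that add atoms: chloroacetone, CC(=O)CCl
Why: Williamson etherification; the C5 hydroxyl is held in a hydrogen bond to the peri carbonyl, so the free C6 phenoxide should be alkylated selectively.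

Step 9
Reactants: 11 [(1S)-5-hydroxy-8-methyl-4-oxo-6-(2-oxopropoxy)-1,2,3,4-tetrahydronaphthalen-1-yl]methyl pivalate
Product: 12 [(5S)-9-hydroxy-3,4-dimethyl-8-oxo-5,6,7,8-tetrahydronaphtho[2,3-b]furan-5-yl]methyl pivalate
Conditions: Amberlyst 15, chlorobenzene, reflux, azeotropic removal of water
Reagents that add atoms: none
Why: Acid-catalysed cyclodehydration of the aryloxyacetone (intramolecular electrophilic aromatic substitution, then loss of water) at the only free ring position should give the 3-methylfuran.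

Step 10
Reactants: 12 [(5S)-9-hydroxy-3,4-dimethyl-8-oxo-5,6,7,8-tetrahydronaphtho[2,3-b]furan-5-yl]methyl pivalate
Product: 13 (5S)-9-hydroxy-5-(hydroxymethyl)-3,4-dimethyl-6,7-dihydronaphtho[2,3-b]furan-8(5H)-one
Conditions: NaOMe, MeOH, 50 °C
Reagents that add atoms: none
Why: Base-mediated transesterification (methanolysis) frees the primary alcohol; the benzylic C5–H is not acidic enough for epimerisation.

Step 11
Reactants: 14 creosol (2-methoxy-4-methylphenol)
Product: 15 1-(2-methoxy-4-methylphenoxy)propan-2-one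
Conditions: chloroacetone, K2CO3, KI (cat.), acetone, reflux
Reagents that add atoms: chloroacetone, CC(=O)CCl
Why: Williamson etherification of the only phenol.

Step 12
Reactants: 15 1-(2-methoxy-4-methylphenoxy)propan-2-one
Product: 16 7-methoxy-3,5-dimethyl-1-benzofuran
Conditions: Amberlyst 15, toluene, reflux, azeotropic removal of water
Reagents that add atoms: none
Why: Acid-catalysed cyclodehydration onto the single free position ortho to the ether oxygen should give the 3-methylbenzofuran.

Step 13
Reactants: 16 7-methoxy-3,5-dimethyl-1-benzofuran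
Product: 17 3,5-dimethyl-1-benzofuran-7-ol
Conditions: NaSEt, DMF, 130 °C; HCl work-up
Reagents that add atoms: none
Why: SN2 demethylation by thiolate, chosen over a Lewis acid to spare the acid-sensitive furan.

Step 14
Reactants: 17 3,5-dimethyl-1-benzofuran-7-ol
Product: 18 7-hydroxy-3,5-dimethyl-1-benzofuran-6-carbaldehyde
Conditions: MgCl2, Et3N, paraformaldehyde, MeCN, reflux; HCl work-up
Reagents that add atoms: paraformaldehyde (as formaldehyde), C=O
Why: Magnesium-phenoxide-directed ortho-formylation; C6 is the only position ortho to the hydroxyl, so C2 and C4 should stay untouched.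

Step 15
Reactants: 18 7-hydroxy-3,5-dimethyl-1-benzofuran-6-carbaldehyde
Product: 19 6-ethenyl-3,5-dimethyl-1-benzofuran-7-ol
Conditions: Ph3PCH3Br (3 equiv), KOtBu (3 equiv), THF, 0 °C to rt
Reagents that add atoms: methyltriphenylphosphonium bromide, C[P+](c1ccccc1)(c1ccccc1)c1ccccc1.[Br-]
Why: Wittig methylenation of the salicylaldehyde with excess ylide (one equivalent is consumed by the phenol).

Step 16
Reactants: 19 6-ethenyl-3,5-dimethyl-1-benzofuran-7-ol
Product: 21 3,5-dimethyl-6-[(3E)-pent-3-en-1-yl]-1-benzofuran-7-ol, via alkylborane 20 (not isolated)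
Conditions: 9-BBN (2.2 equiv), THF, 0 °C to rt; then (E)-1-bromoprop-1-ene, Pd(dppf)Cl2, aq. NaOH, THF, 60 °C
Reagents that add atoms: (E)-1-bromoprop-1-ene, C/C=C/Br; 9-borabicyclo[3.3.1]nonane, B1C2CCCC1CCC2 (boron stays only in intermediate 20)
Why: Anti-Markovnikov hydroboration of the styrene, then B-alkyl Suzuki–Miyaura coupling, which should retain the E geometry of the alkenyl bromide.

Step 17
Reactants: 21 3,5-dimethyl-6-[(3E)-pent-3-en-1-yl]-1-benzofuran-7-ol; 13 (5S)-9-hydroxy-5-(hydroxymethyl)-3,4-dimethyl-6,7-dihydronaphtho[2,3-b]furan-8(5H)-one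
Product: 23 silylene-bridged ketone (5S)-5-{[({3,5-dimethyl-6-[(3E)-pent-3-en-1-yl]-1-benzofuran-7-yl}oxy)di(propan-2-yl)silyl]oxymethyl}-9-hydroxy-3,4-dimethyl-6,7-dihydronaphtho[2,3-b]furan-8(5H)-one, via chlorosilane 22 (not isolated)
Conditions: 21, iPr2SiCl2 (3 equiv), Et3N, CH2Cl2, 0 °C; excess silane evaporated; then 13, imidazole, DMF, rt
Reagents that add atoms: dichlorodi(propan-2-yl)silane, CC(C)[Si](Cl)(Cl)C(C)C
Why: Sequential O-silylation (temporary silicon tether); the primary alcohol of 13 should displace the second chloride, while its chelated, hindered C9 phenol should not react.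

Step 18
Reactants: 23 silylene-bridged ketone
Product: 24 silylene-bridged ortho-hydroxybenzyl alcohol (5S; C8 carbinol as a mixture of epimers; the 8,9-diol corresponding to 23)
Conditions: NaBH4, THF/MeOH, −20 °C to 0 °C; neutral work-up
Reagents that add atoms: none
Why: Borohydride reduction of the aryl ketone; the new carbinol configuration does not matter because C8 becomes trigonal in step 19.

Step 19
Reactants: 24 silylene-bridged ortho-hydroxybenzyl alcohol
Product: 26 silylene-bridged cycloadduct (5S,8R,2′R,3′R; O9 bonded to C3′, C8 bonded to C2′, bridge C5–CH2–O–Si(iPr)2–O–C7′ retained), via ortho-quinone methide 25 (not isolated)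
Conditions: diphenyl phosphate (10 mol%), 4 Å molecular sieves, toluene (0.003 M), 40 °C
Reagents that add atoms: none
Why: Proposed new method: acid-assisted loss of water from the ortho-hydroxybenzyl alcohol should give ortho-quinone methide 25, whose electrophilic C8 is attacked by C2′ of the tethered 3-methylbenzofuran while the carbonyl oxygen closes on the developing tertiary benzylic cation at C3′ (asynchronous inverse-electron-demand oxa-[4+2]); the closest known reactions are hetero-Diels–Alder additions of ortho-quinone methides to enol ethers, furans and 2,3-disubstituted indoles, and silicon-tethered intramolecular Diels–Alder reactions. The dihydropyran ring closes by [4+2] cycloaddition, the benzofuran becoming a cis-fused 2,3-dihydrobenzofuran, and a 12-membered silylene-bridged ring forms at the same time (opened in step 20). C8 is set by the tether: the C5–CH2O arm is pseudoaxial (peri strain with the C4 methyl) and can deliver the benzofuran only to the face it stands on, which should override the expected preference for attack anti to the C5 substituent. C2′ and C3′ follow from suprafacial addition across C2′=C3′ in the endo orientation (benzofuran benzene ring stacked over the dienone), the only orientation the short O–Si–O bridge can span. The step needs regioselectivity (C8 to C2′, O9 to C3′), secured by the polarity of both partners, and chemoselectivity over the E-alkene, the naphthofuran furan and dimerisation, secured by the tether and high dilution.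

Step 20
Reactants: 26 silylene-bridged cycloadduct
Product: 27 (5S,8R,2′R,3′R)-diol (the target with CH2OH in place of the C5 methyl; C7′–OH free)
Conditions: TBAF, THF, 0 °C to rt
Reagents that add atoms: none
Why: Fluoride-mediated cleavage of both Si–O bonds removes the tether under non-acidic conditions that should spare the tertiary benzylic ether.

Step 21
Reactants: 27 (5S,8R,2′R,3′R)-diol
Product: 28 (5S,8R,2′R,3′R)-iodide (CH2I at C5)
Conditions: PPh3, I2, imidazole, CH2Cl2, 0 °C to rt
Reagents that add atoms: iodine, II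
Why: Appel iodination, selective for the primary aliphatic alcohol over the phenol.

Step 22
Reactants: 28 (5S,8R,2′R,3′R)-iodide
Product: 29 target, (5S,8R,2′R,3′R)
Conditions: Bu3SnH, AIBN (cat.), toluene, 80 °C
Reagents that add atoms: none
Why: Radical-chain dehalogenation with tin hydride turns CH2I into the C5 methyl without base, so the nearby phenol cannot be alkylated and no stereocentre is touched.

**Compound list**

1 | 3,4-dimethoxytoluene | Cc1ccc(OC)c(OC)c1 | starting material
2 | methyl 4-(4,5-dimethoxy-2-methylphenyl)-4-oxobutanoate | COC(=O)CCC(=O)c1cc(OC)c(OC)cc1C | intermediate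
3 | methyl 4-(4,5-dimethoxy-2-methylphenyl)pent-4-enoate | COC(=O)CCC(=C)c1cc(OC)c(OC)cc1C | intermediate
4 | methyl (4S)-4-(4,5-dimethoxy-2-methylphenyl)-5-(4,4,5,5-tetramethyl-1,3,2-dioxaborolan-2-yl)pentanoate | COC(=O)CC[C@H](CB1OC(C)(C)C(C)(C)O1)c1cc(OC)c(OC)cc1C | intermediate (not isolated)
5 | methyl (4S)-4-(4,5-dimethoxy-2-methylphenyl)-5-hydroxypentanoate | COC(=O)CC[C@H](CO)c1cc(OC)c(OC)cc1C | intermediate
6 | methyl (4S)-4-(4,5-dimethoxy-2-methylphenyl)-5-(pivaloyloxy)pentanoate | COC(=O)CC[C@H](COC(=O)C(C)(C)C)c1cc(OC)c(OC)cc1C | intermediate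
7 | (4S)-4-(4,5-dimethoxy-2-methylphenyl)-5-(pivaloyloxy)pentanoic acid | OC(=O)CC[C@H](COC(=O)C(C)(C)C)c1cc(OC)c(OC)cc1C | intermediate
8 | (4S)-4-(4,5-dimethoxy-2-methylphenyl)-5-(pivaloyloxy)pentanoyl chloride | O=C(Cl)CC[C@H](COC(=O)C(C)(C)C)c1cc(OC)c(OC)cc1C | intermediate (not isolated)
9 | [(1S)-5,6-dimethoxy-8-methyl-4-oxo-1,2,3,4-tetrahydronaphthalen-1-yl]methyl pivalate | O=C1CC[C@H](COC(=O)C(C)(C)C)c2c(C)cc(OC)c(OC)c12 | intermediate
10 | [(1S)-5,6-dihydroxy-8-methyl-4-oxo-1,2,3,4-tetrahydronaphthalen-1-yl]methyl pivalate | O=C1CC[C@H](COC(=O)C(C)(C)C)c2c(C)cc(O)c(O)c12 | intermediate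
11 | [(1S)-5-hydroxy-8-methyl-4-oxo-6-(2-oxopropoxy)-1,2,3,4-tetrahydronaphthalen-1-yl]methyl pivalate | O=C1CC[C@H](COC(=O)C(C)(C)C)c2c(C)cc(OCC(C)=O)c(O)c12 | intermediate
12 | [(5S)-9-hydroxy-3,4-dimethyl-8-oxo-5,6,7,8-tetrahydronaphtho[2,3-b]furan-5-yl]methyl pivalate | O=C1CC[C@H](COC(=O)C(C)(C)C)c2c(C)c3c(C)coc3c(O)c12 | intermediate
13 | (5S)-9-hydroxy-5-(hydroxymethyl)-3,4-dimethyl-6,7-dihydronaphtho[2,3-b]furan-8(5H)-one | O=C1CC[C@H](CO)c2c(C)c3c(C)coc3c(O)c12 | intermediate
14 | creosol (2-methoxy-4-methylphenol) | Cc1ccc(O)c(OC)c1 | starting material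
15 | 1-(2-methoxy-4-methylphenoxy)propan-2-one | CC(=O)COc1ccc(C)cc1OC | intermediate
16 | 7-methoxy-3,5-dimethyl-1-benzofuran | COc1cc(C)cc2c(C)coc12 | intermediate
17 | 3,5-dimethyl-1-benzofuran-7-ol | Oc1cc(C)cc2c(C)coc12 | intermediate
18 | 7-hydroxy-3,5-dimethyl-1-benzofuran-6-carbaldehyde | O=Cc1c(C)cc2c(C)coc2c1O | intermediate
19 | 6-ethenyl-3,5-dimethyl-1-benzofuran-7-ol | C=Cc1c(C)cc2c(C)coc2c1O | intermediate
20 | 9-{2-[7-(9-borabicyclo[3.3.1]nonan-9-yloxy)-3,5-dimethyl-1-benzofuran-6-yl]ethyl}-9-borabicyclo[3.3.1]nonane | Cc1cc2c(C)coc2c(OB2C3CCCC2CCC3)c1CCB1C2CCCC1CCC2 | intermediate (not isolated)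
21 | 3,5-dimethyl-6-[(3E)-pent-3-en-1-yl]-1-benzofuran-7-ol | C/C=C/CCc1c(C)cc2c(C)coc2c1O | intermediate
22 | chloro({3,5-dimethyl-6-[(3E)-pent-3-en-1-yl]-1-benzofuran-7-yl}oxy)di(propan-2-yl)silane | C/C=C/CCc1c(C)cc2c(C)coc2c1O[Si](Cl)(C(C)C)C(C)C | intermediate (not isolated)
23 | silylene-bridged ketone, (5S) | C/C=C/CCc1c(C)cc2c(C)coc2c1O[Si](C(C)C)(C(C)C)OC[C@H]1CCC(=O)c2c(O)c3occ(C)c3c(C)c21 | intermediate
24 | silylene-bridged ortho-hydroxybenzyl alcohol, (5S), C8 epimers | C/C=C/CCc1c(C)cc2c(C)coc2c1O[Si](C(C)C)(C(C)C)OC[C@H]1CCC(O)c2c(O)c3occ(C)c3c(C)c21 | intermediate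
25 | silylene-linked ortho-quinone methide, (5S), C8=C8a and C4=C4a, C9=O | C/C=C/CCc1c(C)cc2c(C)coc2c1O[Si](C(C)C)(C(C)C)OC[C@H]1CCC=C2C(=O)c3occ(C)c3C(C)=C21 | intermediate (not isolated)
26 | silylene-bridged cycloadduct, (5S,8R,2′R,3′R) | C/C=C/CCc1c(C)cc2c(c1O[Si]5(C(C)C)C(C)C)O[C@@H]1[C@@H]3CC[C@H](CO5)c4c3c(c3occ(C)c3c4C)O[C@]21C | intermediate
27 | (5S,8R,2′R,3′R)-diol, C5–CH2OH and C7′–OH | C/C=C/CCc1c(C)cc2c(c1O)O[C@@H]1[C@@H]3CC[C@H](CO)c4c3c(c3occ(C)c3c4C)O[C@]21C | intermediate
28 | (5S,8R,2′R,3′R)-iodide, C5–CH2I | C/C=C/CCc1c(C)cc2c(c1O)O[C@@H]1[C@@H]3CC[C@H](CI)c4c3c(c3occ(C)c3c4C)O[C@]21C | intermediate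
29 | target, (5S,8R,2′R,3′R) | C/C=C/CCc1c(C)cc2c(c1O)O[C@@H]1[C@@H]3CC[C@H](C)c4c3c(c3occ(C)c3c4C)O[C@]21C | target

**Step count and risks**

Total steps: 22. Longest linear sequence: 16 steps (steps 1 to 10, then 17 to 22).

Steps most likely to fail:

1. Step 19 (key step). After the C8–C2′ bond forms, the cation at C3′ may lose the C2′ proton and re-aromatise faster than O9 closes the ring. The quinone methide may also tautomerise to the 7,8-alkene or react intermolecularly. Fallback, stepwise and with known reaction types: from 24, BF3·OEt2 in CH2Cl2 at −40 °C under high dilution is used deliberately for the intramolecular Friedel–Crafts alkylation of benzofuran C2′ by the ortho-hydroxybenzyl cation. This should give the silylene-bridged 2′-alkylbenzofuran F1, with C8 again fixed by the tether. The O9–C3′ bond is then closed separately by Brønsted-acid-catalysed Markovnikov hydroalkoxylation of the C2′=C3′ double bond by the C9 phenol (camphorsulfonic acid, toluene, 60 °C; six-ring closure, cis fusion for strain reasons). This returns to 26.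

2. Step 3. The ortho-methyl group twists the arene out of the alkene plane, which may erode the face discrimination of the cobalt catalyst and give low enantiomeric purity. Fallback by resolution: from 3, hydroboration with 9-BBN and oxidation gives the racemic methyl 4-(4,5-dimethoxy-2-methylphenyl)-5-hydroxypentanoate F2. Lipase-catalysed acetylation (Burkholderia cepacia lipase, vinyl acetate, tert-butyl methyl ether) then separates the enantiomers as alcohol and acetate. If the S material is the acetate, methyl (4S)-5-acetoxy-4-(4,5-dimethoxy-2-methylphenyl)pentanoate F3, it is methanolysed (K2CO3, MeOH) to return to 5; if the S alcohol is the slow-reacting enantiomer, it is 5 itself.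

3. Step 9. The ring carbon to be attacked is para to the ketone, so the electrophilic ring closure may be slow, and forcing acid may cause decomposition or pivalate loss. Fallback with a palladium-based furan synthesis: from 10, iodination of the only free ring position (N-iodosuccinimide, MeCN, 0 °C) gives the iodocatechol F4. Selective O-allylation of the non-chelated hydroxyl (allyl bromide, K2CO3, acetone) gives the allyl ether F5. Intramolecular Heck cyclisation (5-exo) with double-bond isomerisation (Pd(OAc)2, Na2CO3, HCO2Na, Bu4NCl, DMF, 80 °C) then gives the 3-methylfuran and returns to 12.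

**Further compounds**

F1 | step 19 | silylene-bridged (5S,8R) Friedel–Crafts product, C8 bonded to C2′ of the intact benzofuran, C9–OH free | C/C=C/CCc1c(C)cc2c(C)c([C@@H]3CC[C@H](CO5)c4c3c(O)c3occ(C)c3c4C)oc2c1O[Si]5(C(C)C)C(C)C
F2 | step 3 | racemic methyl 4-(4,5-dimethoxy-2-methylphenyl)-5-hydroxypentanoate | COC(=O)CCC(CO)c1cc(OC)c(OC)cc1C
F3 | step 3 | methyl (4S)-5-acetoxy-4-(4,5-dimethoxy-2-methylphenyl)pentanoate | COC(=O)CC[C@H](COC(C)=O)c1cc(OC)c(OC)cc1C
F4 | step 9 | [(1S)-5,6-dihydroxy-7-iodo-8-methyl-4-oxo-1,2,3,4-tetrahydronaphthalen-1-yl]methyl pivalate | O=C1CC[C@H](COC(=O)C(C)(C)C)c2c(C)c(I)c(O)c(O)c12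
F5 | step 9 | [(1S)-5-hydroxy-7-iodo-8-methyl-4-oxo-6-(prop-2-en-1-yloxy)-1,2,3,4-tetrahydronaphthalen-1-yl]methyl pivalate | O=C1CC[C@H](COC(=O)C(C)(C)C)c2c(C)c(I)c(OCC=C)c(O)c12
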